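A leftover is where the reckoning starts: substrate still in your flask at the end is a debit on the open intermediate, and second reagent or capture agent still there is a credit.

in all of them: partner 10.5 mM; capture agent 0.500 mM
- teal: substrate 10 mM; second reagent 9.00 mM (fed, over 80.0 min); time 80 min; a stirred flask in which second reagent is dosed at a steady rate over 80.0 min without added volume, worked up at 80 min
- grey: substrate 10 mM; second reagent 9.00 mM; time 80 min; everything together in a closed stirred flask, run for 80 min
- violet: substrate 10 mM (fed, over 80.0 min); second reagent 9.00 mM; time 80 min; a stirred flask in which substrate is dosed at a steady rate over 80.0 min without added volume, worked up at 80 min
- blue: substrate 10 mM; second reagent 9.00 mM; one stirred flow tank at steady state, fed with the mixture as stated, mean residence time 80 min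

1. order of the set-ups by the amount of open intermediate at the outlet or at the end, in percent of the substrate put in, highest first (teal / grey / violet / blue)
2. amount of open intermediate at the outlet or at the end, in percent of the substrate put in, teal
3. amount of open intermediate at the outlet or at the end, in percent of the substrate put in, grey
4. amount of open intermediate at the outlet or at the end, in percent of the substrate put in, violet
5. amount of open intermediate at the outlet or at the end, in percent of the substrate put in, blue

- the stated concentrations are those of everything mixed, before any reaction; amounts are the same in each set-up
- the feed brings no volume worth counting
- run time (teal): 80 min

Keep the books in fractions of the substrate charge. Substrate that has gone stands in one of these entries: side product, which took one second reagent with it; open intermediate; target, counted together with its isomer, which took one second reagent on the way; and trapped intermediate, which took one capture agent. Second reagent, charged at 90.0%, less than the substrate, is the limiting reagent for target, and capture agent is charged at 5.00%. Subtract the second reagent and capture agent spent from the substrate spent, and side product and target cancel. Once the dosing is complete, the open intermediate therefore equals the ledger floor, the substrate charge less the charges of second reagent and capture agent, 5.00%, plus second reagent left, plus capture agent left, minus substrate left.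

The debit I can reckon for grey. Substrate falls by its reaction with partner, which is in excess by 5.00%, and its half-life by the side step, 8.6 h, is longer than the 13 min by the partner step, so for a first figure I set the side step aside, knowing that the excess is small and that each bit of side product widens it. That first figure leaves 17.4% of the substrate at 80 min, and I read it as high for both teal and grey, since the side step takes the debit down. Teal's second reagent stands in the flask on average 40.0 min, less than grey's 80 min, so it has less time to be spent and less time to make side product; teal should therefore carry the larger credit and also the larger debit, and I commit to teal above grey on my judgement that the credit outweighs the debit, and my reckoning goes no further.

The forecast gives 59% for teal, 48% for grey, 43% for violet and 37.6% for blue, in the order teal > grey > violet > blue; its ground for teal is that “second reagent is scarce early, so intermediate accumulates”.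

    substrate + partner → open intermediate (k1 = 5.1 /M/min)
    target ⇌ isomer of the product (K2 = 11, k2 = 0.019 /min)
    substrate + second reagent → side product (k3 = 0.15 /M/min)
    second reagent + open intermediate → target (k4 = 1.1 /M/min)
    open intermediate + capture agent → trapped intermediate (k5 = 4.6 /M/min)

The flasks give 58.3% in teal, 48.5% in grey, 43.6% in violet and 37.4% in blue, in the order teal > grey > violet > blue. As charged in grey, substrate has a half-life of 13 min by the partner step alone, shorter than the 70 min of the open intermediate by the second-reagent step alone. Teal's reading stands 53 percentage points above the floor, and that gap is second reagent and capture agent unspent, less substrate unspent; left until 800 min, teal reads 13.8%, and the same gap has shrunk to 8.8 points.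

The constants used here belong to no real substance; the flask was simulated.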